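**Retrosynthetic overview**
1. The inner 2,3-dihydrobenzofuran, fused to the central phenol ring (ring B), is opened at O1–C7a and C3–C3a together. This gives a ring-B aryne and an enantiopure trans-2,3-diaryloxirane.
2. Enabling feature: O1 and C3 of that ring sit on two adjacent carbons of ring B (C7a and C3a), which is an aryne retron, and the excised O1–C2(aryl)–C3(aryl) unit is a stilbene oxide. C4, next to C3a, carries the bulky outer dihydrobenzofuran and steers the oxygen to C7a. The 2-aryl ring has a para oxygen that can be worn as a triflate and decides which oxirane C–O bond breaks. The oxirane C3–O bond is a temporary bond that stores configuration.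
3. Aryne half: the outer dihydrobenzofuran comes from an enantioselective rhodium-carbene C–H insertion followed by C2 epimerisation. Its 3,5-dihydroxyphenyl ring becomes an o-silylaryl triflate by bromination and retro-Brook shift.
4. Oxirane half: Horner–Wadsworth–Emmons olefination, then Shi epoxidation.
5. Ring order: outer dihydrobenzofuran (step 4), oxirane (step 14, temporary), inner dihydrobenzofuran (step 15), then removal of triflate, ethers and acetal.

Key step: step 15

Assumption: Rh2(R-PTAD)4 is taken to deliver the (3R) centre in step 4 (if the sense is opposite, Rh2(S-PTAD)4 is used), and the L-series Shi ketone of step 14 is taken as a purchasable catalyst.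

**Step 1**
Reactants: 1 5-bromobenzene-1,3-diol
Product: 2 1,3-bis(benzyloxy)-5-bromobenzene
Conditions: BnBr (2.2 equiv), K2CO3, DMF, 60 °C
Reagents that add atoms: benzyl bromide, BrCc1ccccc1
Why: Williamson ether synthesis on both phenols; the benzyl ethers survive Grignard formation, hydrazine, MnO2, the carbene step and CF3CO2H and leave later by hydrogenolysis.

**Step 2**
Reactants: 3 5-bromo-2-hydroxybenzonitrile; 4 4-(benzyloxy)benzyl chloride
Product: 5 2-{[4-(benzyloxy)phenyl]methoxy}-5-bromobenzonitrile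
Conditions: K2CO3, KI (cat.), DMF, 60 °C
Reagents that add atoms: none
Why: Williamson ether synthesis installs the benzylic O–CH2 group whose C–H bond is the later insertion site; nitrile and aryl bromide are inert to K2CO3.

**Step 3**
Reactants: 2 1,3-bis(benzyloxy)-5-bromobenzene; 5 2-{[4-(benzyloxy)phenyl]methoxy}-5-bromobenzonitrile
Product: 8 [3,5-bis(benzyloxy)phenyl](2-{[4-(benzyloxy)phenyl]methoxy}-5-bromophenyl)methanone hydrazone, via arylmagnesium bromide 6 (not isolated), via N-H ketimine 7 (not isolated)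
Conditions: 2, Mg, THF, reflux; 5, CuBr (5 mol %), THF, reflux; MeOH, 0 °C; N2H4·H2O, AcOH (cat.), EtOH, 70 °C
Reagents that add atoms: hydrazine, NN
Why: Grignard addition to the nitrile stops at the magnesium ketiminate, and the freed N-H ketimine undergoes transimination with hydrazine more readily than a hindered ketone would condense; the aryl bromide of 5 does not exchange with an arylmagnesium reagent.

**Step 4**
Reactants: 8 the hydrazone
Product: 11 (2R,3R)-3-[3,5-bis(benzyloxy)phenyl]-2-[4-(benzyloxy)phenyl]-5-bromo-2,3-dihydro-1-benzofuran, via diaryldiazomethane 9 (not isolated), via cis-dihydrobenzofuran 10 (not isolated)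
Conditions: MnO2 (10 equiv), CH2Cl2, 0 °C to rt, filter; Rh2(R-PTAD)4 (1 mol %), CH2Cl2, 0 °C; then CF3CO2H, 0 °C to rt
Reagents that add atoms: none
Why: Hydrazone oxidation gives a donor/donor diazo compound, whose enantioselective intramolecular rhodium-carbene C–H insertion into the benzylic ether CH2 closes the ring as the cis isomer with the catalyst setting C3 (R); acid then ionises the para-alkoxybenzylic C2–O bond reversibly and the intact C3 steers reclosure to the more stable trans isomer (C2 becomes R).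

**Step 5**
Reactants: 11 the trans bromide
Product: 13 (2R,3R)-3-[3,5-bis(benzyloxy)phenyl]-2-[4-(benzyloxy)phenyl]-2,3-dihydro-1-benzofuran-5-carbaldehyde, via aryllithium 12 (not isolated)
Conditions: n-BuLi (1.1 equiv), THF, −78 °C; DMF; then H2O
Reagents that add atoms: N,N-dimethylformamide, CN(C)C=O
Why: Bromine–lithium exchange and formylation with DMF (Bouveault aldehyde synthesis); exchange at −78 °C outruns benzylic deprotonation, so both stereocentres stay untouched.

**Step 6**
Reactants: 13 the aldehyde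
Product: 14 (2R,3R)-3-[3,5-bis(benzyloxy)phenyl]-2-[4-(benzyloxy)phenyl]-5-(1,3-dioxolan-2-yl)-2,3-dihydro-1-benzofuran
Conditions: HOCH2CH2OH, pyridinium p-toluenesulfonate (cat.), toluene, reflux, Dean–Stark
Reagents that add atoms: ethane-1,2-diol, OCCO
Why: Acetalisation masks the aldehyde against n-BuLi (step 9) and against the aryne (step 15); the trans ring is the thermodynamic isomer and is safe under weak acid.

**Step 7**
Reactants: 14 the dioxolane
Product: 15 5-[(2R,3R)-5-(1,3-dioxolan-2-yl)-2-(4-hydroxyphenyl)-2,3-dihydro-1-benzofuran-3-yl]benzene-1,3-diol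
Conditions: H2 (1 atm), 10% Pd/C, EtOAc–EtOH, rt
Reagents that add atoms: none
Why: Neutral hydrogenolysis removes the three primary aryl benzyl ethers faster than the secondary cyclic benzylic C2–O bond is cleaved, and the acetal is inert without acid.

**Step 8**
Reactants: 15 the triphenol
Product: 16 4-bromo-5-[(2R,3S)-5-(1,3-dioxolan-2-yl)-2-(4-hydroxyphenyl)-2,3-dihydro-1-benzofuran-3-yl]benzene-1,3-diol (same spatial arrangement; the C3 descriptor changes by priority only)
Conditions: NBS (1.0 equiv), MeCN, −40 to 0 °C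
Reagents that add atoms: N-bromosuccinimide, O=C1CCC(=O)N1Br
Why: Electrophilic aromatic bromination hits the resorcinol ring, by far the most electron-rich arene, para to one OH and ortho to the other as in 5-alkylresorcinols; the two such positions are equivalent by rotation, so one monobromide should result.

**Step 9**
Reactants: 16 the bromoresorcinol
Product: 20 3-[(2R,3S)-5-(1,3-dioxolan-2-yl)-2-(4-hydroxyphenyl)-2,3-dihydro-1-benzofuran-3-yl]-5-hydroxy-2-(trimethylsilyl)phenyl trifluoromethanesulfonate, via tris(trimethylsilyl) ether 17 (not isolated), via lithium phenoxide 18 (not isolated), via bis(silyl ether) triflate 19 (not isolated)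
Conditions: (Me3Si)2NH, THF, 65 °C, evaporate; n-BuLi (1.05 equiv), THF, −78 to −40 °C; PhNTf2, −78 °C to rt; MeOH–aq. NaHCO3, rt
Reagents that add atoms: hexamethyldisilazane, C[Si](C)(C)N[Si](C)(C)C; N-phenylbis(trifluoromethanesulfonimide), O=S(=O)(N(c1ccccc1)S(=O)(=O)C(F)(F)F)C(F)(F)F
Why: This is the standard route to o-silylaryl triflates: persilylation, bromine–lithium exchange and a 1,3 O-to-C silyl shift (retro-Brook rearrangement) that can only involve the silyloxy group ortho to lithium and so tells the two ring-B oxygens apart, then triflation of the single phenoxide and methanolysis of the remaining aryl silyl ethers.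

**Step 10**
Reactants: 20 the diphenol
Product: 21 3-{(2R,3S)-5-(1,3-dioxolan-2-yl)-2-[4-(methoxymethoxy)phenyl]-2,3-dihydro-1-benzofuran-3-yl}-5-(methoxymethoxy)-2-(trimethylsilyl)phenyl trifluoromethanesulfonate
Conditions: MOMCl, i-Pr2NEt, CH2Cl2, 0 °C to rt
Reagents that add atoms: chloromethyl methyl ether, COCCl
Why: O-alkylation caps the two phenols, which would otherwise add to the aryne; an amine base at low temperature does not trigger the silyl triflate.

**Step 11**
Reactants: 22 3,5-dihydroxybenzaldehyde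
Product: 23 3,5-bis(methoxymethoxy)benzaldehyde
Conditions: MOMCl, i-Pr2NEt, CH2Cl2, 0 °C to rt
Reagents that add atoms: chloromethyl methyl ether, COCCl
Why: O-alkylation gives ether-type groups that are stable to fluoride and base and keep this ring from becoming electron-poor.

**Step 12**
Reactants: 24 diethyl (4-hydroxybenzyl)phosphonate
Product: 25 4-[(diethoxyphosphoryl)methyl]phenyl trifluoromethanesulfonate
Conditions: Tf2O, pyridine, CH2Cl2, 0 °C
Reagents that add atoms: trifluoromethanesulfonic anhydride, O=S(=O)(OS(=O)(=O)C(F)(F)F)C(F)(F)F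
Why: Phenol sulfonylation turns the para oxygen into a strongly electron-withdrawing group that is still one mild step away from the phenol.

**Step 13**
Reactants: 23 3,5-bis(methoxymethoxy)benzaldehyde; 25 the phosphonate
Product: 26 4-{(E)-2-[3,5-bis(methoxymethoxy)phenyl]ethenyl}phenyl trifluoromethanesulfonate
Conditions: NaH, THF, 0 °C to rt
Reagents that add atoms: none
Why: The Horner–Wadsworth–Emmons reaction of a benzylic phosphonate with an aromatic aldehyde gives the E-stilbene.

**Step 14**
Reactants: 26 the E-stilbene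
Product: 27 4-{(2S,3S)-3-[3,5-bis(methoxymethoxy)phenyl]oxiran-2-yl}phenyl trifluoromethanesulfonate
Conditions: 1,2:4,5-di-O-isopropylidene-β-L-erythro-2,3-hexodiulo-2,6-pyranose (30 mol %), Oxone (2KHSO5·KHSO4·K2SO4), K2CO3, Na2B4O7 buffer, Bu4NHSO4 (cat.), MeCN–CH2(OMe)2–H2O, 0 °C
Reagents that add atoms: potassium peroxymonosulfate, [K+].[O-]S(=O)(=O)OO
Why: Shi epoxidation of a trans-stilbene, the best substrate class for the chiral dioxirane; the D-series ketone gives (R,R)-stilbene oxides, so the L-series ketone sets both centres as S, and the triflate makes the oxirane robust to handling.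

**Step 15**
Reactants: 21 the o-silylaryl triflate; 27 the (2S,3S)-oxirane
Product: 30 4-[(2R,3R)-3-[3,5-bis(methoxymethoxy)phenyl]-4-{(2R,3R)-5-(1,3-dioxolan-2-yl)-2-[4-(methoxymethoxy)phenyl]-2,3-dihydro-1-benzofuran-3-yl}-6-(methoxymethoxy)-2,3-dihydro-1-benzofuran-2-yl]phenyl trifluoromethanesulfonate, via aryne 28 (not isolated), via oxiranium betaine 29 (not isolated)
Conditions: CsF (4 equiv), 27 (3 equiv, excess recovered), MeCN–toluene 1:1, 4 Å MS, 25 to 40 °C
Reagents that add atoms: none
Why: Proposed new method: fluoride strips Me3Si from 21 and triflate leaves to give aryne 28; the oxirane oxygen of 27 adds to the aryne carbon remote from the dihydrobenzofuranyl substituent to give betaine 29, whose O-aryloxiranium ionises at the benzylic C–O bond next to the 3,5-bis(methoxymethoxy)phenyl ring, and the ortho aryl anion collapses on that carbon. The closest known reaction type is the fluoride-induced insertion of arynes into the benzylic C–O bond of styrene oxide to give 3-aryl-2,3-dihydrobenzofurans; the extension lies in 2,3-diaryloxiranes, chirality transfer and a choice between two benzylic C–O bonds. The one new ring (O1–C2–C3–C3a–C7a) closes in a formally 5-endo-tet mode, which rules out a concerted backside displacement and so demands stepwise ionisation and front-side ion-pair collapse. C2 keeps its oxirane C–O bond untouched and is transferred unchanged (S becomes R by priority change only), while C3 is re-formed with retention because collapse on the face just vacated by oxygen is fastest and also gives the less strained 2,3-trans ring, so that even a rotated cation converges on the same isomer under control of C2. Three selectivities are needed: aryne regiochemistry, secured by the steric bulk flanking one aryne terminus (the methoxymethoxy group on ring B is electronically almost neutral); the site of C–O cleavage, secured by the para triflate, which destabilises the competing benzylic cation where a para ether would direct cleavage the wrong way; and chemoselectivity for the weakly nucleophilic oxirane, secured by the masked aldehyde, capped phenols, excess 27 and slow aryne release from poorly soluble CsF.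

**Step 16**
Reactants: 30 the aryl triflate
Product: 31 4-[(2R,3R)-3-[3,5-bis(methoxymethoxy)phenyl]-4-{(2R,3R)-5-(1,3-dioxolan-2-yl)-2-[4-(methoxymethoxy)phenyl]-2,3-dihydro-1-benzofuran-3-yl}-6-(methoxymethoxy)-2,3-dihydro-1-benzofuran-2-yl]phenol
Conditions: Et4NOH (35% aq.), 1,4-dioxane, rt; pH 7 buffer
Reagents that add atoms: none
Why: Hydroxide attacks sulfur of the aryl triflate (S–O cleavage), a known mild detriflation; ethers and acetal are base-stable and the other 2-aryl group is still capped, so no quinone methide can open the outer ring.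

**Step 17**
Reactants: 31 the phenol
Product: 32 (2R,3R)-3-[(2R,3R)-3-(3,5-dihydroxyphenyl)-6-hydroxy-2-(4-hydroxyphenyl)-2,3-dihydro-1-benzofuran-4-yl]-2-(4-hydroxyphenyl)-2,3-dihydro-1-benzofuran-5-carbaldehyde
Conditions: 2 M aq. HCl–MeOH–THF (1:4:4), 40 °C, argon, high dilution
Reagents that add atoms: water, O
Why: Acid-catalysed transacetalisation of the four methoxymethyl ethers and hydrolysis of the dioxolane; any reversible opening at a C2–O bond recloses to the trans ring under control of the untouched C3, and dilution suppresses aldehyde–resorcinol condensation.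

**Compound list**
1 | 5-bromobenzene-1,3-diol | Oc1cc(O)cc(Br)c1 | starting material
2 | 1,3-bis(benzyloxy)-5-bromobenzene | Brc1cc(OCc2ccccc2)cc(OCc2ccccc2)c1 | intermediate
3 | 5-bromo-2-hydroxybenzonitrile | N#Cc1cc(Br)ccc1O | starting material
4 | 4-(benzyloxy)benzyl chloride | ClCc1ccc(OCc2ccccc2)cc1 | starting material
5 | 2-{[4-(benzyloxy)phenyl]methoxy}-5-bromobenzonitrile | N#Cc1cc(Br)ccc1OCc1ccc(OCc2ccccc2)cc1 | intermediate
6 | [3,5-bis(benzyloxy)phenyl]magnesium bromide | Br[Mg]c1cc(OCc2ccccc2)cc(OCc2ccccc2)c1 | intermediate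
7 | N-H ketimine from 5 and 6 | N=C(c1cc(Br)ccc1OCc1ccc(OCc2ccccc2)cc1)c1cc(OCc2ccccc2)cc(OCc2ccccc2)c1 | intermediate
8 | hydrazone of the diaryl ketone (C=N geometry not defined) | NN=C(c1cc(Br)ccc1OCc1ccc(OCc2ccccc2)cc1)c1cc(OCc2ccccc2)cc(OCc2ccccc2)c1 | intermediate
9 | diaryldiazomethane | [N-]=[N+]=C(c1cc(Br)ccc1OCc1ccc(OCc2ccccc2)cc1)c1cc(OCc2ccccc2)cc(OCc2ccccc2)c1 | intermediate
10 | (2S,3R)-cis-3-[3,5-bis(benzyloxy)phenyl]-2-[4-(benzyloxy)phenyl]-5-bromo-2,3-dihydro-1-benzofuran | Brc1ccc2c(c1)[C@@H](c1cc(OCc3ccccc3)cc(OCc3ccccc3)c1)[C@@H](c1ccc(OCc3ccccc3)cc1)O2 | intermediate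
11 | (2R,3R)-trans-3-[3,5-bis(benzyloxy)phenyl]-2-[4-(benzyloxy)phenyl]-5-bromo-2,3-dihydro-1-benzofuran | Brc1ccc2c(c1)[C@@H](c1cc(OCc3ccccc3)cc(OCc3ccccc3)c1)[C@H](c1ccc(OCc3ccccc3)cc1)O2 | intermediate
12 | 5-lithio derivative of 11 (2R,3R) | [Li]c1ccc2c(c1)[C@@H](c1cc(OCc3ccccc3)cc(OCc3ccccc3)c1)[C@H](c1ccc(OCc3ccccc3)cc1)O2 | intermediate
13 | (2R,3R)-3-[3,5-bis(benzyloxy)phenyl]-2-[4-(benzyloxy)phenyl]-2,3-dihydro-1-benzofuran-5-carbaldehyde | O=Cc1ccc2c(c1)[C@@H](c1cc(OCc3ccccc3)cc(OCc3ccccc3)c1)[C@H](c1ccc(OCc3ccccc3)cc1)O2 | intermediate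
14 | (2R,3R)-3-[3,5-bis(benzyloxy)phenyl]-2-[4-(benzyloxy)phenyl]-5-(1,3-dioxolan-2-yl)-2,3-dihydro-1-benzofuran | O1CCOC1c1ccc2c(c1)[C@@H](c1cc(OCc3ccccc3)cc(OCc3ccccc3)c1)[C@H](c1ccc(OCc3ccccc3)cc1)O2 | intermediate
15 | 5-[(2R,3R)-5-(1,3-dioxolan-2-yl)-2-(4-hydroxyphenyl)-2,3-dihydro-1-benzofuran-3-yl]benzene-1,3-diol | O1CCOC1c1ccc2c(c1)[C@@H](c1cc(O)cc(O)c1)[C@H](c1ccc(O)cc1)O2 | intermediate
16 | 4-bromo-5-[(2R,3S)-5-(1,3-dioxolan-2-yl)-2-(4-hydroxyphenyl)-2,3-dihydro-1-benzofuran-3-yl]benzene-1,3-diol | O1CCOC1c1ccc2c(c1)[C@@H](c1cc(O)cc(O)c1Br)[C@H](c1ccc(O)cc1)O2 | intermediate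
17 | tris(trimethylsilyl) ether of 16 (2R,3S) | O1CCOC1c1ccc2c(c1)[C@@H](c1cc(O[Si](C)(C)C)cc(O[Si](C)(C)C)c1Br)[C@H](c1ccc(O[Si](C)(C)C)cc1)O2 | intermediate
18 | lithium 2-(trimethylsilyl)phenoxide formed by the O-to-C silyl shift (2R,3S) | O1CCOC1c1ccc2c(c1)[C@@H](c1cc(O[Si](C)(C)C)cc(O[Li])c1[Si](C)(C)C)[C@H](c1ccc(O[Si](C)(C)C)cc1)O2 | intermediate
19 | bis(O-trimethylsilyl) ether of 20 (2R,3S) | O1CCOC1c1ccc2c(c1)[C@@H](c1cc(O[Si](C)(C)C)cc(OS(=O)(=O)C(F)(F)F)c1[Si](C)(C)C)[C@H](c1ccc(O[Si](C)(C)C)cc1)O2 | intermediate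
20 | 3-[(2R,3S)-5-(1,3-dioxolan-2-yl)-2-(4-hydroxyphenyl)-2,3-dihydro-1-benzofuran-3-yl]-5-hydroxy-2-(trimethylsilyl)phenyl trifluoromethanesulfonate | O1CCOC1c1ccc2c(c1)[C@@H](c1cc(O)cc(OS(=O)(=O)C(F)(F)F)c1[Si](C)(C)C)[C@H](c1ccc(O)cc1)O2 | intermediate
21 | 3-{(2R,3S)-5-(1,3-dioxolan-2-yl)-2-[4-(methoxymethoxy)phenyl]-2,3-dihydro-1-benzofuran-3-yl}-5-(methoxymethoxy)-2-(trimethylsilyl)phenyl trifluoromethanesulfonate | O1CCOC1c1ccc2c(c1)[C@@H](c1cc(OCOC)cc(OS(=O)(=O)C(F)(F)F)c1[Si](C)(C)C)[C@H](c1ccc(OCOC)cc1)O2 | intermediate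
22 | 3,5-dihydroxybenzaldehyde | O=Cc1cc(O)cc(O)c1 | starting material
23 | 3,5-bis(methoxymethoxy)benzaldehyde | O=Cc1cc(OCOC)cc(OCOC)c1 | intermediate
24 | diethyl (4-hydroxybenzyl)phosphonate | CCOP(=O)(Cc1ccc(O)cc1)OCC | starting material
25 | 4-[(diethoxyphosphoryl)methyl]phenyl trifluoromethanesulfonate | CCOP(=O)(Cc1ccc(OS(=O)(=O)C(F)(F)F)cc1)OCC | intermediate
26 | 4-{(E)-2-[3,5-bis(methoxymethoxy)phenyl]ethenyl}phenyl trifluoromethanesulfonate | FC(F)(F)S(=O)(=O)Oc1ccc(/C=C/c2cc(OCOC)cc(OCOC)c2)cc1 | intermediate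
27 | 4-{(2S,3S)-3-[3,5-bis(methoxymethoxy)phenyl]oxiran-2-yl}phenyl trifluoromethanesulfonate | COCOc1cc(OCOC)cc(c1)[C@H]1[C@H](c2ccc(OS(=O)(=O)C(F)(F)F)cc2)O1 | intermediate
28 | ring-B aryne from 21 (didehydro between the former C–Si and C–OTf carbons; 2R,3R) | O1CCOC1c1ccc2c(c1)[C@@H](C1=CC(OCOC)=CC#C1)[C@H](c1ccc(OCOC)cc1)O2 | intermediate
29 | O-aryloxiranium/aryl anion betaine (configurations as in 21 and 27) | O1CCOC1c1ccc2c(c1)[C@@H](c1cc(OCOC)cc([O+]3[C@@H](c4ccc(OS(=O)(=O)C(F)(F)F)cc4)[C@@H]3c5cc(OCOC)cc(OCOC)c5)[c-]1)[C@H](c1ccc(OCOC)cc1)O2 | intermediate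
30 | protected bis(dihydrobenzofuran) aryl triflate (all four centres R; full name in step 15) | O1CCOC1c1ccc2c(c1)[C@@H](c1cc(OCOC)cc3c1[C@@H](c1cc(OCOC)cc(OCOC)c1)[C@H](c1ccc(OS(=O)(=O)C(F)(F)F)cc1)O3)[C@H](c1ccc(OCOC)cc1)O2 | intermediate
31 | phenol obtained from 30 (all four centres R; full name in step 16) | O1CCOC1c1ccc2c(c1)[C@@H](c1cc(OCOC)cc3c1[C@@H](c1cc(OCOC)cc(OCOC)c1)[C@H](c1ccc(O)cc1)O3)[C@H](c1ccc(OCOC)cc1)O2 | intermediate
32 | (2R,3R)-3-[(2R,3R)-3-(3,5-dihydroxyphenyl)-6-hydroxy-2-(4-hydroxyphenyl)-2,3-dihydro-1-benzofuran-4-yl]-2-(4-hydroxyphenyl)-2,3-dihydro-1-benzofuran-5-carbaldehyde | O=Cc1ccc2c(c1)[C@@H](c1cc(O)cc3c1[C@@H](c1cc(O)cc(O)c1)[C@H](c1ccc(O)cc1)O3)[C@H](c1ccc(O)cc1)O2 | target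

**Step count**
Total step count: 17. Longest linear sequence: 12 steps (2, 3, 4, 5, 6, 7, 8, 9, 10, 15, 16, 17; the same length starting from step 1).

**Steps most likely to fail**

1. **Step 15.**
   - What may go wrong: addition of the oxirane oxygen to the hindered aryne terminus; ionisation of the other benzylic C–O bond; a 1,2-hydride shift in the opened cation (Meinwald-type); proton capture by the aryl anion from acetonitrile; self-consumption of the aryne, because the oxirane is a weak nucleophile.
   - Fallback (known chemistry, from 21, rejoining at 32): the aryne is generated with CsF in DMF. The known insertion of arynes into the C=O bond of DMF, followed by aqueous hydrolysis, should give the salicylaldehyde F1, again with oxygen on the remote carbon.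
   - Addition of 3,5-bis(methoxymethoxy)phenylmagnesium bromide (2.5 equiv) gives the o-hydroxybenzhydrol F2, and p-toluenesulfinic acid in CH2Cl2 converts it into the sulfone F3.
   - Cs2CO3 with [4-(methoxymethoxy)benzyl]dimethylsulfonium tetrafluoroborate releases the o-quinone methide, which undergoes the known [4+1] annulation with the sulfur ylide to give the trans-dihydrobenzofuran pentaether F4. The two trans diastereomers are separated by chromatography, or biased by a sulfonium salt of an enantiopure sulfide.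
   - F4 is unmasked under the conditions of step 17 to reach 32.

2. **Step 8.**
   - What may go wrong: bromination between the two hydroxyl groups because the wanted position is crowded by the benzylic substituent; a second bromination; attack on the 4-hydroxyphenyl ring.
   - Fallback (from 15, rejoining at 16): temporary steric shielding. TIPSCl and imidazole in DMF give the tris(triisopropylsilyl) ether F5, in which the position between the two bulky silyloxy groups is blocked and para direction dominates.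
   - NBS then gives the monobromide F6, and Bu4NF in THF returns 16.

3. **Step 17.**
   - What may go wrong: acid-induced ionisation of the C2–O bond of the inner ring once its 2-aryl group is a free phenol and its ring oxygen is the more basic one, followed by Friedel–Crafts capture; condensation of the freed aldehyde with the resorcinol rings.
   - Fallback (from 30, rejoining at 32): the order of the endgame is inverted. The acid unmasking is run on 30 while the electron-withdrawing triflate still switches off ionisation at the inner C2, giving the pentaphenol aldehyde triflate F7.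
   - The triflate is removed last with Et4NOH in dioxane at 0 °C under argon to give 32.

**Further compounds**
F1 | step 15 | 2-{(2R,3R)-5-(1,3-dioxolan-2-yl)-2-[4-(methoxymethoxy)phenyl]-2,3-dihydro-1-benzofuran-3-yl}-6-hydroxy-4-(methoxymethoxy)benzaldehyde | O1CCOC1c1ccc2c(c1)[C@@H](c1cc(OCOC)cc(O)c1C=O)[C@H](c1ccc(OCOC)cc1)O2
F2 | step 15 | o-hydroxybenzhydrol from F1 (carbinol centre undefined) | O1CCOC1c1ccc2c(c1)[C@@H](c1cc(OCOC)cc(O)c1C(O)c1cc(OCOC)cc(OCOC)c1)[C@H](c1ccc(OCOC)cc1)O2
F3 | step 15 | 2-[aryl(4-methylbenzenesulfonyl)methyl]phenol from F2 (sulfone centre undefined) | O1CCOC1c1ccc2c(c1)[C@@H](c1cc(OCOC)cc(O)c1C(c1cc(OCOC)cc(OCOC)c1)S(=O)(=O)c1ccc(C)cc1)[C@H](c1ccc(OCOC)cc1)O2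
F4 | step 15 | penta(methoxymethyl) ether dioxolane of 32 (all four centres R) | O1CCOC1c1ccc2c(c1)[C@@H](c1cc(OCOC)cc3c1[C@@H](c1cc(OCOC)cc(OCOC)c1)[C@H](c1ccc(OCOC)cc1)O3)[C@H](c1ccc(OCOC)cc1)O2
F5 | step 8 | tris(triisopropylsilyl) ether of 15 (2R,3R) | O1CCOC1c1ccc2c(c1)[C@@H](c1cc(O[Si](C(C)C)(C(C)C)C(C)C)cc(O[Si](C(C)C)(C(C)C)C(C)C)c1)[C@H](c1ccc(O[Si](C(C)C)(C(C)C)C(C)C)cc1)O2
F6 | step 8 | tris(triisopropylsilyl) ether of 16 (2R,3S) | O1CCOC1c1ccc2c(c1)[C@@H](c1cc(O[Si](C(C)C)(C(C)C)C(C)C)cc(O[Si](C(C)C)(C(C)C)C(C)C)c1Br)[C@H](c1ccc(O[Si](C(C)C)(C(C)C)C(C)C)cc1)O2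
F7 | step 17 | 4-[(2R,3R)-3-(3,5-dihydroxyphenyl)-4-[(2R,3R)-5-formyl-2-(4-hydroxyphenyl)-2,3-dihydro-1-benzofuran-3-yl]-6-hydroxy-2,3-dihydro-1-benzofuran-2-yl]phenyl trifluoromethanesulfonate | O=Cc1ccc2c(c1)[C@@H](c1cc(O)cc3c1[C@@H](c1cc(O)cc(O)c1)[C@H](c1ccc(OS(=O)(=O)C(F)(F)F)cc1)O3)[C@H](c1ccc(O)cc1)O2
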